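**Strategy.** Everything rests on disconnecting the ether oxygen from C9 and, in the same stroke, C9 from C8 (eunicellin numbering). In the forward sense a copper carbenoid at C9 of a 2,6-cis-tetrahydropyran diazoketone is captured by the ring oxygen, closing the tetrahydrofuran-3-one ring (O, C2, C1, C10, C9). The allyl oxonium ylide then undergoes a [2,3]-shift that enlarges the six-membered oxane to the nine-membered oxonene and installs the (Z)-C6=C7 alkene. The step exploits the fact that C9 is flanked by the ether oxygen and is homoallylic (C9–C8–C7=C6) to the ring alkene. Diels–Alder annulation of the cyclohexane ring and a late ε-lactone closure (C3–O–C16) complete the skeleton.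

Key step: step 11

Remark on numbering: eunicellin numbering is used throughout. The ether oxygen bridges C2 and C9; the cyclohexane is C1/C10–C14; the oxonene is O/C2–C9; the lactone is C3–O–C16(=O)–C15(C17)–C14–C1–C2; methyl groups sit on C3, C7, C11 and C15. The target is (1S,2S,3S,6Z,9S,10R,11R,14R,15R).

Assumption: 2-(2-bromoethyl)-1,3-dioxolane, methacrolein, ethyl propiolate, tributyl(1-ethoxyvinyl)stannane and methyl vinyl ketone are taken as commercial.

**Step 1**
Reactants: 1 2-(2-bromoethyl)-1,3-dioxolane; 2 methacrolein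
Product: 4 rac-1-(1,3-dioxolan-2-yl)-4-methylpent-4-en-3-ol, via Grignard reagent 3 (not isolated)
Conditions: Mg, THF, 25 °C; then 2, −78 → 0 °C; H2O work-up
Reagents that add atoms: none
Why: Grignard 1,2-addition to the enal carbonyl is fast at low temperature and should outcompete conjugate addition; the carbinol centre forms as a racemate and is resolved in step 2.

**Step 2**
Reactants: 4 rac-1-(1,3-dioxolan-2-yl)-4-methylpent-4-en-3-ol
Product: 5 (S)-1-(1,3-dioxolan-2-yl)-4-methylpent-4-en-3-ol
Conditions: Ti(OiPr)4 (cat.), D-(−)-diisopropyl tartrate, t-BuOOH (0.6 equiv), 4 Å MS, CH2Cl2, −20 °C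
Reagents that add atoms: none
Why: Sharpless kinetic resolution, in which the D-(−)-tartrate titanium catalyst should epoxidise the (R)-enantiomer much faster, so that the (S)-alcohol (the future C6, which relays chirality to C2) is recovered; at most half of the racemate can be carried on.

**Step 3**
Reactants: 5 (S)-1-(1,3-dioxolan-2-yl)-4-methylpent-4-en-3-ol; 6 ethyl propiolate
Product: 7 ethyl (E)-3-{[(3S)-1-(1,3-dioxolan-2-yl)-4-methylpent-4-en-3-yl]oxy}prop-2-enoate
Conditions: N-methylmorpholine, CH2Cl2, 25 °C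
Reagents that add atoms: none
Why: Amine-catalysed oxa-Michael addition of the secondary alcohol to the ynoate should give the (E)-β-alkoxyacrylate without touching the carbinol stereocentre.

**Step 4**
Reactants: 7 ethyl (E)-3-{[(3S)-1-(1,3-dioxolan-2-yl)-4-methylpent-4-en-3-yl]oxy}prop-2-enoate
Product: 8 ethyl (E)-3-{[(3S)-2-methyl-6-oxohex-1-en-3-yl]oxy}prop-2-enoate
Conditions: 1 M HCl, THF, 25 °C
Reagents that add atoms: water (O)
Why: Acid-catalysed acetal hydrolysis should unmask the aldehyde, while the β-alkoxyacrylate (a deactivated vinylogous carbonate) and the allylic ether resist dilute acid at room temperature.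

**Step 5**
Reactants: 8 ethyl (E)-3-{[(3S)-2-methyl-6-oxohex-1-en-3-yl]oxy}prop-2-enoate
Product: 9 ethyl 2-[(2S,3R,6S)-3-hydroxy-6-(prop-1-en-2-yl)oxan-2-yl]acetate
Conditions: SmI2 (2.5 equiv), MeOH, THF, 0 °C
Reagents that add atoms: none
Why: SmI2-mediated reductive ketyl–olefin cyclisation (6-exo radical addition to the β-alkoxyacrylate) should run through a chair transition state with the isopropenyl group equatorial and the samarium ketyl chelated to the ester, which sets C2 cis to C6 and the C3 hydroxyl trans to the C2 side chain.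

**Step 6**
Reactants: 9 ethyl 2-[(2S,3R,6S)-3-hydroxy-6-(prop-1-en-2-yl)oxan-2-yl]acetate
Product: 10 ethyl 2-[(2S,6S)-3-oxo-6-(prop-1-en-2-yl)oxan-2-yl]acetate
Conditions: Dess–Martin periodinane, CH2Cl2, 25 °C
Reagents that add atoms: none
Why: Dess–Martin oxidation is neutral and should leave the ester, the alkene and the C2 stereocentre (α to the new ketone) untouched.

**Step 7**
Reactants: 10 ethyl 2-[(2S,6S)-3-oxo-6-(prop-1-en-2-yl)oxan-2-yl]acetate
Product: 11 ethyl 2-[(2S,3S,6S)-3-hydroxy-3-methyl-6-(prop-1-en-2-yl)oxan-2-yl]acetate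
Conditions: MeMgCl, THF, −78 °C; H2O work-up
Reagents that add atoms: methylmagnesium chloride (C[Mg]Cl)
Why: Chelation-controlled Grignard addition, in which the ketone is far more electrophilic than the ester at −78 °C and methyl should enter equatorially, anti to the C2 side chain on the magnesium chelate of ketone and ring oxygen, giving the axial (3S) tertiary alcohol with C3–O cis to the C2 side chain.

**Step 8**
Reactants: 11 ethyl 2-[(2S,3S,6S)-3-hydroxy-3-methyl-6-(prop-1-en-2-yl)oxan-2-yl]acetate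
Product: 12 ethyl 2-[(2S,3S,6S)-3-(tert-butyldimethylsilyloxy)-3-methyl-6-(prop-1-en-2-yl)oxan-2-yl]acetate
Conditions: TBSOTf, 2,6-lutidine, CH2Cl2, 0 °C
Reagents that add atoms: tert-butyldimethylsilyl triflate (CC(C)(C)[Si](C)(C)OS(=O)(=O)C(F)(F)F)
Why: Silyl triflate with a hindered pyridine base is the standard silylation of tertiary alcohols and masks the C3 hydroxyl against O–H insertion in step 11.

**Step 9**
Reactants: 12 ethyl 2-[(2S,3S,6S)-3-(tert-butyldimethylsilyloxy)-3-methyl-6-(prop-1-en-2-yl)oxan-2-yl]acetate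
Product: 13 2-[(2S,3S,6S)-3-(tert-butyldimethylsilyloxy)-3-methyl-6-(prop-1-en-2-yl)oxan-2-yl]acetic acid
Conditions: LiOH, THF/MeOH/H2O, 25 °C; then 1 M HCl to pH 4
Reagents that add atoms: lithium hydroxide ([Li+].[OH-])
Why: Saponification of the ethyl ester, in which the tertiary silyl ether is stable to hydroxide and any reversible retro-oxa-Michael opening would reclose to the more stable 2,6-cis oxane.

**Step 10**
Reactants: 13 2-[(2S,3S,6S)-3-(tert-butyldimethylsilyloxy)-3-methyl-6-(prop-1-en-2-yl)oxan-2-yl]acetic acid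
Product: 15 1-diazo-3-[(2S,3S,6S)-3-(tert-butyldimethylsilyloxy)-3-methyl-6-(prop-1-en-2-yl)oxan-2-yl]propan-2-one, via mixed anhydride 14 (not isolated)
Conditions: i-BuOCOCl, Et3N, Et2O, −20 °C; then CH2N2, Et2O, 0 °C
Reagents that add atoms: diazomethane (C=[N+]=[N-])
Why: Acylation of diazomethane by the mixed carbonic anhydride (first stage of an Arndt–Eistert sequence) should give the α-diazoketone without epimerising C2.

**Step 11**
Reactants: 15 1-diazo-3-[(2S,3S,6S)-3-(tert-butyldimethylsilyloxy)-3-methyl-6-(prop-1-en-2-yl)oxan-2-yl]propan-2-one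
Product: 17 (1S,2S,5Z,8S)-2-(tert-butyldimethylsilyloxy)-2,6-dimethyl-11-oxabicyclo[6.2.1]undec-5-en-9-one, via oxonium ylide 16 (not isolated)
Conditions: Cu(CF3COCHCOCF3)2 (5 mol %), CH2Cl2, reflux, slow addition of 15
Reagents that add atoms: none
Why: Loss of N2 on copper should give an electrophilic carbenoid at C9 that is attacked by a lone pair of the oxane oxygen, and the resulting allyl oxonium ylide 16 should rearrange by a concerted suprafacial [2,3]-sigmatropic shift that forms C8–C9, cleaves O–C6 and moves the double bond to C6=C7. The closest known reaction type is metal-carbenoid oxonium ylide formation/[2,3]-rearrangement of 2-alkenyl cyclic ethers with three-atom ring expansion. The tetrahydrofuran-3-one ring (O/C2/C1/C10/C9) closes by 5-exo capture of the tethered carbenoid through O–C9 bond formation, and the nine-membered oxonene arises by ring expansion of the oxane, not by direct medium-ring closure. The new stereocentre C9 is controlled by C2 and C6: the acyl tether on C2 and the cis-related isopropenyl group on C6 lie on the same face of the oxonium ring, so C8 can only be delivered to the C9 face syn to C3, giving the cis-bridged (2S,9S) ether. The step needs ylide formation to outrun carbenoid C–H insertion and needs the Z alkene; the electron-poor hexafluoroacetylacetonate ligands on copper (instead of a rhodium carboxylate) and the equatorial isopropenyl group in the envelope transition state are expected to secure both.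

**Step 12**
Reactants: 17 (1S,2S,5Z,8S)-2-(tert-butyldimethylsilyloxy)-2,6-dimethyl-11-oxabicyclo[6.2.1]undec-5-en-9-one
Product: 18 (1S,2S,5Z,8S)-2-(tert-butyldimethylsilyloxy)-2,6-dimethyl-11-oxabicyclo[6.2.1]undeca-5,9-dien-9-yl trifluoromethanesulfonate
Conditions: NaN(SiMe3)2, PhNTf2, THF, −78 °C; aq NH4Cl work-up
Reagents that add atoms: N-phenylbis(trifluoromethanesulfonimide) (O=S(=O)(N(c1ccccc1)S(=O)(=O)C(F)(F)F)C(F)(F)F)
Why: Kinetic enolate formation should occur toward the C1 methylene because the C9 hydrogen is at the bridgehead of the oxabicycle, and O-sulfonylation with the triflimide gives the C10 enol triflate regioselectively.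

**Step 13**
Reactants: 18 (1S,2S,5Z,8S)-2-(tert-butyldimethylsilyloxy)-2,6-dimethyl-11-oxabicyclo[6.2.1]undeca-5,9-dien-9-yl trifluoromethanesulfonate; 19 tributyl(1-ethoxyvinyl)stannane
Product: 20 tert-butyl{[(1S,2S,5Z,8S)-9-(1-ethoxyethenyl)-2,6-dimethyl-11-oxabicyclo[6.2.1]undeca-5,9-dien-2-yl]oxy}dimethylsilane
Conditions: Pd(PPh3)4 (cat.), LiCl, THF, reflux
Reagents that add atoms: none
Why: Stille coupling of the enol triflate with the α-alkoxyvinylstannane (chloride assists transmetallation) should install the 2-ethoxy-1,3-diene C1=C10–C11(OEt)=C12.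

**Step 14**
Reactants: 20 tert-butyl{[(1S,2S,5Z,8S)-9-(1-ethoxyethenyl)-2,6-dimethyl-11-oxabicyclo[6.2.1]undeca-5,9-dien-2-yl]oxy}dimethylsilane; 21 methyl vinyl ketone
Product: 23 tricyclic methyl ketone (C10=C11 ethyl enol ether; C14 acetyl trans to C2; C3 OTBS; 6Z), via C14-epimeric cycloadducts 22 (not isolated)
Conditions: toluene, 110 °C, sealed tube, trace hydroquinone; then K2CO3, MeOH, 25 °C
Reagents that add atoms: none
Why: Diels–Alder reaction, in which the 2-alkoxydiene directs the acetyl group to C14 ("para" to OEt), the dienophile should approach C1 on the face opposite the C3–C8 bridge (setting C1), and base equilibration through the enolate converts the exo/endo mixture into the C14 epimer with the acetyl group equatorial and trans to C2.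

**Step 15**
Reactants: 23 tricyclic methyl ketone (C10=C11 ethyl enol ether; C14 acetyl trans to C2; C3 OTBS; 6Z)
Product: 25 tricyclic C11 ketone (cis ring fusion; C14 prop-1-en-2-yl; C3 OTBS; 6Z), via isopropenyl enol ether 24 (not isolated)
Conditions: Ph3PCH3Br, KOtBu, THF, 0 → 25 °C; then 1 M HCl, THF, 25 °C
Reagents that add atoms: methylenetriphenylphosphorane (C=P(c1ccccc1)(c1ccccc1)c1ccccc1); water (O)
Why: Wittig methylenation of the methyl ketone followed by acid hydrolysis of the enol ether, in which C10 is protonated (and can equilibrate through the enol) to the more stable cis ring fusion with H10 syn to H1.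

**Step 16**
Reactants: 25 tricyclic C11 ketone (cis ring fusion; C14 prop-1-en-2-yl; C3 OTBS; 6Z)
Product: 27 C11 tertiary acetate (11R; C14 prop-1-en-2-yl; C3 OTBS), via lithium alkoxide 26 (not isolated)
Conditions: MeLi, THF, −78 °C; then Ac2O, −78 → 25 °C
Reagents that add atoms: methyllithium ([Li]C); acetic anhydride (CC(=O)OC(C)=O)
Why: 1,2-Addition of methyllithium should occur on the convex face of the cis-fused bicycle, anti to the axial C9 substituent on C10, placing the methyl group syn to H10 (11R), and the hindered tertiary lithium alkoxide is acetylated in situ by acetic anhydride.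

**Step 17**
Reactants: 27 C11 tertiary acetate (11R; C14 prop-1-en-2-yl; C3 OTBS)
Product: 29 (15R)-C16 primary alcohol (C11 acetate; C3 OTBS), via alkylborane 28 (not isolated)
Conditions: 9-BBN, THF, 0 → 25 °C; then H2O2, aq NaOH, 0 °C
Reagents that add atoms: hydrogen peroxide (OO)
Why: Hydroboration–oxidation, in which 9-BBN should add only to the 1,1-disubstituted alkene (boron to C16) and, on the rotamer with C14–H eclipsing C15=C16 (the other rotamers clash with the equatorial C2 on C1), from the face remote from C1, giving (15R) as in the hydroboration of trans-2-substituted isopropenylcyclohexanes such as isopulegol ethers.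

**Step 18**
Reactants: 29 (15R)-C16 primary alcohol (C11 acetate; C3 OTBS)
Product: 30 C3,C16-diol (C11 acetate)
Conditions: Bu4NF, THF, 50 °C
Reagents that add atoms: none
Why: Fluoride-mediated cleavage of the tertiary silyl ether under non-acidic conditions, chosen because acid would trigger transannular attack of the free C3 hydroxyl on the C6=C7 alkene.

**Step 19**
Reactants: 30 C3,C16-diol (C11 acetate)
Product: 33 target CNP0332402.2, via hydroxy aldehyde 31 (not isolated), via lactol 32 (not isolated)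
Conditions: TEMPO (cat.), PhI(OAc)2, CH2Cl2, 25 °C
Reagents that add atoms: none
Why: Oxoammonium-mediated (TEMPO) oxidative lactonisation, in which the primary alcohol is oxidised to the aldehyde, the nearby tertiary C3 hydroxyl should trap it as the seven-membered lactol, and this is oxidised on to the ε-lactone while the tertiary alcohol itself is inert.

**Compound list**

1 | 2-(2-bromoethyl)-1,3-dioxolane | BrCCC1OCCO1 | starting material
2 | methacrolein | CC(=C)C=O | starting material
3 | [2-(1,3-dioxolan-2-yl)ethyl]magnesium bromide | Br[Mg]CCC1OCCO1 | intermediate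
4 | rac-1-(1,3-dioxolan-2-yl)-4-methylpent-4-en-3-ol | CC(=C)C(O)CCC1OCCO1 | intermediate
5 | (S)-1-(1,3-dioxolan-2-yl)-4-methylpent-4-en-3-ol | C=C(C)[C@@H](O)CCC1OCCO1 | intermediate
6 | ethyl propiolate | C#CC(=O)OCC | starting material
7 | ethyl (E)-3-{[(3S)-1-(1,3-dioxolan-2-yl)-4-methylpent-4-en-3-yl]oxy}prop-2-enoate | C=C(C)[C@@H](O/C=C/C(=O)OCC)CCC1OCCO1 | intermediate
8 | ethyl (E)-3-{[(3S)-2-methyl-6-oxohex-1-en-3-yl]oxy}prop-2-enoate | C=C(C)[C@@H](O/C=C/C(=O)OCC)CCC=O | intermediate
9 | ethyl 2-[(2S,3R,6S)-3-hydroxy-6-(prop-1-en-2-yl)oxan-2-yl]acetate | C=C(C)[C@@H]1CC[C@@H](O)[C@H](CC(=O)OCC)O1 | intermediate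
10 | ethyl 2-[(2S,6S)-3-oxo-6-(prop-1-en-2-yl)oxan-2-yl]acetate | C=C(C)[C@@H]1CCC(=O)[C@H](CC(=O)OCC)O1 | intermediate
11 | ethyl 2-[(2S,3S,6S)-3-hydroxy-3-methyl-6-(prop-1-en-2-yl)oxan-2-yl]acetate | C=C(C)[C@@H]1CC[C@](C)(O)[C@H](CC(=O)OCC)O1 | intermediate
12 | ethyl 2-[(2S,3S,6S)-3-(tert-butyldimethylsilyloxy)-3-methyl-6-(prop-1-en-2-yl)oxan-2-yl]acetate | C=C(C)[C@@H]1CC[C@](C)(O[Si](C)(C)C(C)(C)C)[C@H](CC(=O)OCC)O1 | intermediate
13 | 2-[(2S,3S,6S)-3-(tert-butyldimethylsilyloxy)-3-methyl-6-(prop-1-en-2-yl)oxan-2-yl]acetic acid | C=C(C)[C@@H]1CC[C@](C)(O[Si](C)(C)C(C)(C)C)[C@H](CC(=O)O)O1 | intermediate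
14 | isobutyl carbonic mixed anhydride of 13 | C=C(C)[C@@H]1CC[C@](C)(O[Si](C)(C)C(C)(C)C)[C@H](CC(=O)OC(=O)OCC(C)C)O1 | intermediate
15 | 1-diazo-3-[(2S,3S,6S)-3-(tert-butyldimethylsilyloxy)-3-methyl-6-(prop-1-en-2-yl)oxan-2-yl]propan-2-one | C=C(C)[C@@H]1CC[C@](C)(O[Si](C)(C)C(C)(C)C)[C@H](CC(=O)C=[N+]=[N-])O1 | intermediate
16 | bicyclic allyl oxonium ylide (O+ bonded to C2, C6 and C9; carbanion at C9 next to the C10 ketone) | C=C(C)[C@@H]1CC[C@](C)(O[Si](C)(C)C(C)(C)C)[C@@H]2CC(=O)[CH-][O+]12 | intermediate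
17 | (1S,2S,5Z,8S)-2-(tert-butyldimethylsilyloxy)-2,6-dimethyl-11-oxabicyclo[6.2.1]undec-5-en-9-one | O=C1C[C@@H]2O[C@H]1C/C(C)=C\CC[C@]2(C)O[Si](C)(C)C(C)(C)C | intermediate
18 | (1S,2S,5Z,8S)-2-(tert-butyldimethylsilyloxy)-2,6-dimethyl-11-oxabicyclo[6.2.1]undeca-5,9-dien-9-yl trifluoromethanesulfonate | FC(F)(F)S(=O)(=O)OC1=C[C@@H]2O[C@H]1C/C(C)=C\CC[C@]2(C)O[Si](C)(C)C(C)(C)C | intermediate
19 | tributyl(1-ethoxyvinyl)stannane | CCCC[Sn](CCCC)(CCCC)C(=C)OCC | starting material
20 | tert-butyl{[(1S,2S,5Z,8S)-9-(1-ethoxyethenyl)-2,6-dimethyl-11-oxabicyclo[6.2.1]undeca-5,9-dien-2-yl]oxy}dimethylsilane | CCOC(=C)C1=C[C@@H]2O[C@H]1C/C(C)=C\CC[C@]2(C)O[Si](C)(C)C(C)(C)C | intermediate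
21 | methyl vinyl ketone | CC(=O)C=C | starting material
22 | Diels–Alder adducts, mixture of C14 epimers (C10=C11 ethyl enol ether, C14 acetyl, C3 OTBS) | CCOC1=C2[C@@H]3C/C(C)=C\CC[C@](C)(O[Si](C)(C)C(C)(C)C)[C@@H](O3)[C@H]2C(C(C)=O)CC1 | intermediate
23 | tricyclic methyl ketone (C10=C11 ethyl enol ether; C14 acetyl trans to C2; C3 OTBS; 6Z; C1, C2, C3, C9, C14 as in the target) | CCOC1=C2[C@@H]3C/C(C)=C\CC[C@](C)(O[Si](C)(C)C(C)(C)C)[C@@H](O3)[C@H]2[C@H](C(C)=O)CC1 | intermediate
24 | tricyclic isopropenyl enol ether (acetyl of 23 converted to prop-1-en-2-yl) | CCOC1=C2[C@@H]3C/C(C)=C\CC[C@](C)(O[Si](C)(C)C(C)(C)C)[C@@H](O3)[C@H]2[C@H](C(C)=C)CC1 | intermediate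
25 | tricyclic C11 ketone (cis ring fusion, H1 and H10 syn; C14 prop-1-en-2-yl; C3 OTBS; 6Z) | O=C1CC[C@@H](C(C)=C)[C@H]2[C@@H]1[C@@H]3C/C(C)=C\CC[C@](C)(O[Si](C)(C)C(C)(C)C)[C@H]2O3 | intermediate
26 | lithium C11 alkoxide (11R, methyl syn to H10) | [Li]O[C@]1(C)CC[C@@H](C(C)=C)[C@H]2[C@@H]1[C@@H]3C/C(C)=C\CC[C@](C)(O[Si](C)(C)C(C)(C)C)[C@H]2O3 | intermediate
27 | C11 tertiary acetate (11R; C14 prop-1-en-2-yl; C3 OTBS) | CC(=O)O[C@]1(C)CC[C@@H](C(C)=C)[C@H]2[C@@H]1[C@@H]3C/C(C)=C\CC[C@](C)(O[Si](C)(C)C(C)(C)C)[C@H]2O3 | intermediate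
28 | B-alkyl-9-borabicyclo[3.3.1]nonane (boron on C16; 15S) | CC(=O)O[C@]1(C)CC[C@@H]([C@@H](C)CB4C5CCCC4CCC5)[C@H]2[C@@H]1[C@@H]3C/C(C)=C\CC[C@](C)(O[Si](C)(C)C(C)(C)C)[C@H]2O3 | intermediate
29 | (15R)-C16 primary alcohol (C11 acetate; C3 OTBS) | CC(=O)O[C@]1(C)CC[C@@H]([C@@H](C)CO)[C@H]2[C@@H]1[C@@H]3C/C(C)=C\CC[C@](C)(O[Si](C)(C)C(C)(C)C)[C@H]2O3 | intermediate
30 | C3,C16-diol (C11 acetate) | CC(=O)O[C@]1(C)CC[C@@H]([C@@H](C)CO)[C@H]2[C@@H]1[C@@H]3C/C(C)=C\CC[C@](C)(O)[C@H]2O3 | intermediate
31 | C16 aldehyde with free C3 hydroxyl | CC(=O)O[C@]1(C)CC[C@@H]([C@@H](C)C=O)[C@H]2[C@@H]1[C@@H]3C/C(C)=C\CC[C@](C)(O)[C@H]2O3 | intermediate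
32 | C16 lactol (seven-membered hemiacetal through the C3 oxygen) | CC(=O)O[C@]1(C)CC[C@@H]2[C@H]3[C@@H]1[C@@H]1C/C(C)=C\CC[C@](C)(OC(O)[C@@H]2C)[C@H]3O1 | intermediate
33 | CNP0332402.2, (1S,2S,3S,6Z,9S,10R,11R,14R,15R)-11-acetoxy-2,9-epoxy eunicell-6-ene 16,3-lactone | CC(=O)O[C@]1(C)CC[C@@H]2[C@H]3[C@@H]1[C@@H]1C/C(C)=C\CC[C@](C)(OC(=O)[C@@H]2C)[C@H]3O1 | target

**Total step count:** 19. **Longest linear sequence:** 19 steps (fully linear; all partners are commercial).

**Steps most likely to fail**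

1. Step 11 (key step). What may go wrong: the oxonium ylide may rearrange through both envelope transition states, eroding the alkene geometry, and carbenoid C–H insertion may compete with ylide formation. Fallback: the rearrangement of 15 is accepted as an E/Z mixture and the unwanted (E)-bicyclic ketone F1 is not separated. The mixture is heated with EtSH and AIBN in benzene, where reversible thiyl-radical addition to C6=C7 should drain the more strained (E)-oxonene into the (Z)-isomer, so that all material rejoins the route at 17.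

2. Step 17. What may go wrong: insufficient facial discrimination of the isopropenyl group, giving the C15 epimer. Fallback: from 27 the stereocentre is set by catalyst control instead of substrate control. Copper-hydride-catalysed enantioselective anti-Markovnikov hydroboration (CuCl, KOtBu, the matched enantiomer of DTBM-SEGPHOS, pinacolborane, THF) should give the (15S) pinacol boronate F2, which is oxidised (NaBO3, THF/H2O) to alcohol 29, where the route is rejoined.

3. Step 19. What may go wrong: slow closure of the seven-membered lactol, so that oxidation stalls at the aldehyde, with possible epimerisation at C15 on standing. Fallback: from 30 the hydroxy aldehyde 31 is isolated after a short TEMPO/PhI(OAc)2 oxidation and oxidised further (NaClO2, NaH2PO4, 2-methyl-2-butene, t-BuOH/H2O) to the seco hydroxy acid F3. This is activated as the 2,4,6-trichlorobenzoyl mixed anhydride F4 (2,4,6-trichlorobenzoyl chloride, Et3N, THF) and cyclised under high dilution with DMAP in toluene (Yamaguchi lactonisation), rejoining the route at 33.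

**Further compounds**

F1 | step 11 | (1S,2S,5E,8S)-2-(tert-butyldimethylsilyloxy)-2,6-dimethyl-11-oxabicyclo[6.2.1]undec-5-en-9-one | O=C1C[C@@H]2O[C@H]1C/C(C)=C/CC[C@]2(C)O[Si](C)(C)C(C)(C)C
F2 | step 17 | (15S)-C16 pinacol boronate of 27 | CC(=O)O[C@]1(C)CC[C@@H]([C@@H](C)CB4OC(C)(C)C(C)(C)O4)[C@H]2[C@@H]1[C@@H]3C/C(C)=C\CC[C@](C)(O[Si](C)(C)C(C)(C)C)[C@H]2O3
F3 | step 19 | seco hydroxy acid (C16 carboxylic acid, free C3 hydroxyl) | CC(=O)O[C@]1(C)CC[C@@H]([C@@H](C)C(=O)O)[C@H]2[C@@H]1[C@@H]3C/C(C)=C\CC[C@](C)(O)[C@H]2O3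
F4 | step 19 | 2,4,6-trichlorobenzoyl mixed anhydride of F3 | CC(=O)O[C@]1(C)CC[C@@H]([C@@H](C)C(=O)OC(=O)c4c(Cl)cc(Cl)cc4Cl)[C@H]2[C@@H]1[C@@H]3C/C(C)=C\CC[C@](C)(O)[C@H]2O3
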